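## The problem

Compound 30 is a depside. Ring A (a 2,4-dimethoxy-6-pentylbenzoyl group) and ring B (2-hydroxy-6-pentylbenzoic acid) are held together only by an aryl ester from the ring A carboxyl to the C4 oxygen of ring B. There is no stereocenter, so the task is one of regiochemistry and chemoselectivity. Ring B carries three acidic oxygen functions (C1 carboxyl, C2 hydroxyl, C4 oxygen), and only the C4 oxygen may be acylated. The acyl donor is hindered by an ortho methoxy and an ortho pentyl group. The aryl ester will not tolerate hydroxide, alkoxide or amine nucleophiles. The 2-hydroxybenzoic acid of ring B loses CO2 easily on heating or in strong acid. The ring A methyl ethers rule out any late Lewis acid ether cleavage. The ring B acid therefore needs a mask that comes off under neutral conditions at the end, and the two ring B oxygens must be told apart before the ester is made. The feature that invites a ring synthesis is the pattern of ring B: oxygen at C2 and C4 with hydrogen at C3 between them, carboxyl at C1, pentyl at C6, hydrogen at C5. A four-carbon vinylketene (C2, C5, C6, C1, its carbonyl oxygen becoming the C2 hydroxyl) and an oxygen-bearing alkyne (C3, C4) give exactly this arrangement, with the two oxygens differentiated.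

## Retrosynthesis

**30 to 29.** The last bond cut is the O–CH2Ph bond of benzyl ester 29. Hydrogenolysis is neutral and leaves the aryl ester, the methyl ethers and the free salicylic acid alone. A methyl or tert-butyl ester would need base or strong acid here, which the depside ester or the decarboxylation-prone acid would not survive.

**29 to 27 and 23.** The acyl C–O bond between the rings is cut next, giving ring A acid 27 (used as its chloride 28) and ring B phenol 23. This is the only bond between the two halves, so the route is convergent. The forward reaction must acylate the C4 hydroxyl of 23 and not the C2 hydroxyl. The C2 hydroxyl is hydrogen-bonded to the neighbouring ester carbonyl and is flanked by it, which should secure this.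

**23 to 22.** Phenol 23 is traced back to its C4 triisopropylsilyl ether 22 by cutting the Si–O bond. The silyl group is not added as a protection step. It arrives with the alkyne in the ring-forming step, so the C2 and C4 oxygens are different from the moment ring B exists.

**22 to 9 and 17.** The ring B bonds C2–C3, C4–C5 and C1–C2 are cut. This gives acid chloride 9, the precursor of vinylketene 18, and siloxyalkyne 17. Compared with building the ring by aldol chemistry or by oxidizing a cyclohexanedione, this cut delivers an aromatic ring at the right oxidation level with ester, pentyl group and both oxygens in place. Both precursors are acyclic and small. The forward step must generate 18 from 9 and let it be captured by 17 faster than the acyl terminus closes onto its own ester oxygen. The [2+2] addition must also occur in the sense set by the polarization of 17. Cyclobutenone 19, dienylketene 20 and dienone 21 lie on the way.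

**9 to 6 and 7.** Acid chloride 9 comes from half ester 8, which comes from cyclic anhydride 6 and benzyl alcohol 7 by cutting the ester C–O bond. Opening a cyclic anhydride is the simplest way to put one benzyl ester and one free acid on a symmetrical five-carbon diacid. The double-bond position in 8 is not critical: the 2-ene and 3-ene isomers of the acid chloride give the same vinylketene 18 by 1,4- or 1,2-loss of HCl.

**6 to 1 and 2.** Anhydride 6 is the dehydration product of 3-pentylglutaconic acid 5. Cutting the C3–C4 bond of 5 leads to triester 3, the Michael adduct of dimethyl malonate 2 and methyl oct-2-ynoate 1. This carries the pentyl group in from a commodity ynoate and avoids a cross-coupling next to an acidic methylene group. The forward steps must only hydrolyse 3 and remove one carboxyl (through triacid 4). Alkene isomers converge at 6.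

**17 to 10 and 11.** The alkyne triple bond of 17 is formed by loss of HBr from bromovinyl ether 15 (through acetylide 16). Ether 15 comes from vinyl ether 13 by bromination and loss of HBr through dibromide 14. Ether 13 comes from tetrahydrofuran 10 (through enolate 12) and silyl chloride 11. This follows the classical route to alkoxyethynes and needs no unsubstituted ynolate, which is awkward to generate cleanly.

**27 to 24.** The aryl–carboxyl bond of 27 is cut to aryllithium 26 and CO2. Aryllithium 26 comes from bromide 25, made by bromination of commercial 1,3-dimethoxy-5-pentylbenzene 24. Bromination goes para to a methoxy group and so fixes the carboxyl position that direct lithiation of 24 (between the two methoxy groups) would miss.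

## Roads not taken

**Alternative 1:** Ring A by aryne carbomagnesiation. The cut is at the aryl–pentyl and aryl–carboxyl bonds of ring A. In the forward direction, dihalide A1 (1-bromo-2-iodo-3,5-dimethoxybenzene) is treated with an excess of a pentylmagnesium halide. Iodine–magnesium exchange and loss of magnesium halide give aryne A2 (3,5-dimethoxybenzyne). A second Grignard molecule adds at the aryne carbon remote from the adjacent methoxy group, and the aryl Grignard is carboxylated to acid A3 (2,4-dimethoxy-6-pentylbenzoic acid, identical with 27).

- Merits: two C–C bonds in one flask, no ring closure to worry about, and the acid forms directly.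
- Weak points: A1 is not a catalogue compound and its preparation has its own regiochemical questions. The regiochemistry of addition rests on the directing effect of one methoxy group. Ring A is also the easy half of the molecule.
- Comparison: counted from A1, this is one step against two from 24, so it is at least as short. The chosen plan sets against it a cheap commercial arene and a regiochemistry fixed by ordinary electrophilic substitution. The aryne route also does nothing for ring B, where the real difficulty lies.

**Alternative 2:** Ring A as a cyclohexanedione, aromatized late. The cut is at ring A bonds C1–C6 and C2–C3. The sodium salt of dimethyl malonate 2 adds to enone A4 ((E)-non-3-en-2-one), and the methyl ketone enolate closes onto a malonate ester to give A5 (racemic methyl 2-hydroxy-4-oxo-6-pentylcyclohex-1-ene-1-carboxylate). Oxidative aromatization and methylation give A6 (methyl 2,4-dimethoxy-6-pentylbenzoate), which is hydrolysed to 27.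

- Merits: very cheap materials, a ring closure that is long established for pentylresorcinol derivatives, and easy scale-up.
- Weak points: the stereocenter is made only to be destroyed. The aromatization needs an oxidant that tends to halogenate the electron-rich ring. The doubly ortho-substituted methyl ester A6 is slow to saponify. The sequence is about four steps for an acid that takes two from 24.
- Comparison: run with a benzyl ester instead of the methyl ester, the same annulation would be a well-tried entry to ring B phenol 23 and more certain than step 9. The chosen plan sets against this that ring B is born aromatic with no oxidation step, and that its two oxygens leave the ring-forming step already differentiated.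

**Alternative 3:** Ring B folded from a masked triketo ester. The cut is at the ring B C1–C6 bond. Heating dioxinone A7 (6-(2,4-dioxononyl)-2,2-dimethyl-4H-1,3-dioxin-4-one) with benzyl alcohol 7 releases an acylketene that is trapped as A8 (benzyl 3,5,7-trioxododecanoate). Its C2 then attacks the C7 ketone and dehydration gives A9 (benzyl 2,4-dihydroxy-6-pentylbenzoate, identical with 23).

- Merits: mild, biomimetic, and it reaches 23 without a silyl ether stage. The reaction class is well established, and in certainty of the ring-forming event this road is better than the chosen one.
- Weak points: A7 itself takes several steps of dianion acylation. The triketo ester can also cyclize through oxygen to pyranones. Both hydroxyls of the product are free.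
- Comparison: in step count the two roads are about level. The chosen plan sets against it precursors made from commodity chemicals by classical reactions, a single regiochemical outcome once the [2+2] step follows the alkyne polarization, and a C4 oxygen that is masked from the start. The chosen key step carries more risk, which is why its fallback joins the route again at 23.

Key step: step 9

## Route

Remark on the chemistry: 3 and 5 are handled as mixtures of alkene isomers, which converge at 6. Compound 6 is drawn as the dione, although it is expected to exist largely as its enol, 6-hydroxy-4-pentyl-2H-pyran-2-one.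

Step 1
Reactants: 1 methyl oct-2-ynoate; 2 dimethyl malonate
Product: 3 trimethyl 2-pentylprop-1-ene-1,3,3-tricarboxylate (mixture of alkene isomers)
Conditions: NaOMe (1.05 equiv), MeOH, 0 °C to reflux; then AcOH
Reagents that add atoms: none
Why: Michael addition of the malonate anion to the beta carbon of an acetylenic ester. The adduct is a vinylogous malonate that holds the base as its anion, so a full equivalent is used and released with acetic acid.

Step 2
Reactants: 3 trimethyl 2-pentylprop-1-ene-1,3,3-tricarboxylate
Product: 5 3-pentylpent-2-enedioic acid (E/Z mixture), via triacid 4 (not isolated)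
Conditions: 6 M HCl, AcOH, 100 °C
Reagents that add atoms: water, O
Why: Acid-catalysed ester hydrolysis followed by malonic acid decarboxylation of the alkenylmalonic acid 4, the classical way to 3-substituted glutaconic acids. Acid is used so that the vinylogous malonate anion, which resists saponification, is never formed.

Step 3
Reactants: 5 3-pentylpent-2-enedioic acid
Product: 6 4-pentyl-2H-pyran-2,6(3H)-dione (3-pentylglutaconic anhydride)
Conditions: Ac2O, 80 °C; evaporate
Reagents that add atoms: none
Why: Cyclodehydration through the mixed anhydride. The methylene protons of glutaconic derivatives exchange easily, so E and Z acid both funnel into the six-membered anhydride, which is stabilized as its hydroxypyranone enol.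

Step 4
Reactants: 6 4-pentyl-2H-pyran-2,6(3H)-dione; 7 benzyl alcohol
Product: 8 (2Z)-5-(benzyloxy)-5-oxo-3-pentylpent-2-enoic acid
Conditions: BnOH (1.05 equiv), toluene, 80 °C
Reagents that add atoms: none
Why: Alcoholysis of a cyclic anhydride at the more electrophilic, non-conjugated carbonyl gives one ester and one acid. The ring fixes the cis arrangement of the two arms. Any 3-ene tautomer present is harmless because it leads to the same ketene in step 9.

Step 5
Reactants: 8 (2Z)-5-(benzyloxy)-5-oxo-3-pentylpent-2-enoic acid
Product: 9 (2Z)-5-(benzyloxy)-5-oxo-3-pentylpent-2-enoyl chloride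
Conditions: (COCl)2 (1.2 equiv), DMF (cat.), CH2Cl2, 0 °C; evaporate cold, use at once
Reagents that add atoms: oxalyl chloride, ClC(=O)C(Cl)=O
Why: Standard conversion of an acid to its chloride through the catalytic chloroiminium species. No base is present, so the acidic methylene group is left untouched until step 9.

Step 6
Reactants: 10 tetrahydrofuran; 11 chlorotri(propan-2-yl)silane
Product: 13 ethenyloxy-tri(propan-2-yl)silane, via lithium ethenolate 12 (not isolated)
Conditions: n-BuLi, THF, 25 °C, 16 h; then iPr3SiCl, DMPU, 0 to 25 °C
Reagents that add atoms: none
Why: 2-Lithiotetrahydrofuran undergoes cycloreversion to ethene and the lithium enolate of acetaldehyde, which is silylated on oxygen by the hindered silyl chloride. This is the usual preparation of silyl vinyl ethers.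

Step 7
Reactants: 13 ethenyloxy-tri(propan-2-yl)silane
Product: 15 [(Z)-2-bromoethenyl]oxy-tri(propan-2-yl)silane (Z expected to predominate), via dibromide 14 (not isolated)
Conditions: Br2, CH2Cl2, −78 °C; then iPr2NEt, −78 to 25 °C
Reagents that add atoms: bromine, BrBr
Why: Bromine adds to the enol ether, and the alpha-bromo ether 14 then loses HBr toward the bromomethyl carbon, as in the classical preparation of 2-bromovinyl ethers. A hindered amine is chosen so that it does not quaternize at the alpha-bromo ether carbon.

Step 8
Reactants: 15 [(Z)-2-bromoethenyl]oxy-tri(propan-2-yl)silane
Product: 17 ethynyloxy-tri(propan-2-yl)silane ((triisopropylsilyloxy)ethyne), via lithium acetylide 16 (not isolated)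
Conditions: LiN(iPr)2 (2.2 equiv), THF, −78 to 0 °C; then H2O, cold pentane extraction, distillation
Reagents that add atoms: none
Why: Anti elimination of HBr from the Z bromovinyl ether (the hydrogen on the oxygen-bearing carbon is trans to bromine), the dehydrohalogenation that gives alkoxyethynes. The second equivalent of amide holds the product as acetylide 16 until the quench. The bulky silyl group retards attack at silicon and silyl migration to carbon.

Step 9
Reactants: 9 (2Z)-5-(benzyloxy)-5-oxo-3-pentylpent-2-enoyl chloride; 17 ethynyloxy-tri(propan-2-yl)silane
Product: 22 benzyl 2-hydroxy-6-pentyl-4-(triisopropylsilyloxy)benzoate, via vinylketene 18 (not isolated), via cyclobutenone 19 (not isolated), via dienylketene 20 (not isolated), via cyclohexadienone 21 (not isolated)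
Conditions: 17 (2.5 equiv), NEt3 (1.1 equiv), toluene, 0 °C, 9 added over 2 h; 25 °C; then 80 °C
Reagents that add atoms: none
Why: Proposed new method: NEt3 removes the doubly activated C4 proton of 9 and chloride leaves (1,4-dehydrochlorination), which should give vinylketene 18 with its ester turned away from the acyl terminus, because the Z acid chloride holds the COCl group on the inner side of the developing planar anion; the closest known reaction type is the Danheiser benzannulation, in which vinylketenes made from 3-alkylbut-2-enoyl chlorides with NEt3 or from cyclobutenones combine with siloxyalkynes to give resorcinol monosilyl ethers, and the new element is the ester on the vinyl terminus. The nucleophilic CH carbon of 17 attacks the ketene carbonyl carbon and the four-membered ring closes to 19, a stepwise [2+2] cycloaddition that forms C2–C3 and C4–C5 (ring B numbering). On warming, 19 opens by four-electron conrotatory electrocyclic cleavage of the old ketene C–C bond to dienylketene 20. Ring B then closes by a thermal six-electron disrotatory electrocyclization of 20 that joins the ketene carbon to the ester-bearing vinyl carbon (C1–C2), and enolization of the beta-keto ester 21 gives the phenol. No stereocenter remains in 22. The selectivity needed is the regiochemistry of the [2+2] step, and it is secured by the polarization of 17, whose oxygen lone pair makes the CH terminus the nucleophile, so that oxygen ends at C4 and hydrogen at C3. The competing closure of the acyl terminus onto the ester oxygen, which would give a 6-benzyloxypyran-2-one, is countered by the outward ester geometry of 18, by slow addition of 9 into an excess of 17 so that the ketene is trapped as it forms, and by heating only after 9 is consumed.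

Step 10
Reactants: 22 benzyl 2-hydroxy-6-pentyl-4-(triisopropylsilyloxy)benzoate
Product: 23 benzyl 2,4-dihydroxy-6-pentylbenzoate
Conditions: Bu4NF, AcOH, THF, 0 °C
Reagents that add atoms: none
Why: Fluoride cleavage of an aryl silyl ether, driven by the Si–F bond. Acetic acid buffers the phenoxide so that the benzyl ester is not attacked.

Step 11
Reactants: 24 1,3-dimethoxy-5-pentylbenzene
Product: 25 1-bromo-2,4-dimethoxy-6-pentylbenzene
Conditions: NBS (1.0 equiv), MeCN, 0 to 25 °C
Reagents that add atoms: N-bromosuccinimide, O=C1CCC(=O)N1Br
Why: Electrophilic aromatic bromination para to one methoxy group and ortho to the other. The position between the two methoxy groups is buttressed and reacts more slowly, and one equivalent limits dibromination.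

Step 12
Reactants: 25 1-bromo-2,4-dimethoxy-6-pentylbenzene
Product: 27 2,4-dimethoxy-6-pentylbenzoic acid, via aryllithium 26 (not isolated)
Conditions: n-BuLi, THF, −78 °C; CO2 (gas); then aq. HCl
Reagents that add atoms: carbon dioxide, O=C=O
Why: Bromine–lithium exchange followed by carboxylation of the aryllithium. Low temperature and a prompt CO2 quench keep 26 from moving its lithium to the position between the methoxy groups.

Step 13
Reactants: 27 2,4-dimethoxy-6-pentylbenzoic acid; 23 benzyl 2,4-dihydroxy-6-pentylbenzoate
Product: 29 benzyl 4-[(2,4-dimethoxy-6-pentylbenzoyl)oxy]-2-hydroxy-6-pentylbenzoate, via acid chloride 28 (not isolated)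
Conditions: (COCl)2, DMF (cat.), CH2Cl2, 0 to 25 °C, evaporate; then 23 (1.0 equiv), NEt3, DMAP (cat.), CH2Cl2, 0 to 25 °C
Reagents that add atoms: none
Why: Acylation of a phenol by an aroyl chloride with nucleophilic catalysis. The C2 hydroxyl of 23 is locked in a hydrogen bond to the ester carbonyl and is hindered, so the free C4 hydroxyl reacts, as is usual in depside synthesis.

Step 14
Reactants: 29 benzyl 4-[(2,4-dimethoxy-6-pentylbenzoyl)oxy]-2-hydroxy-6-pentylbenzoate
Product: 30 4-[(2,4-dimethoxy-6-pentylbenzoyl)oxy]-2-hydroxy-6-pentylbenzoic acid
Conditions: H2 (1 atm), Pd/C (10 wt% palladium on carbon), EtOAc, 25 °C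
Reagents that add atoms: none
Why: Hydrogenolysis of a benzyl ester under neutral conditions. The aryl ester, the methyl ethers and the salicylic acid are inert to it.

## Compound list

1 | methyl oct-2-ynoate | CCCCCC#CC(=O)OC | starting material
2 | dimethyl malonate | COC(=O)CC(=O)OC | starting material
3 | trimethyl 2-pentylprop-1-ene-1,3,3-tricarboxylate (alkene isomer mixture, drawn without geometry) | CCCCCC(=CC(=O)OC)C(C(=O)OC)C(=O)OC | intermediate
4 | 2-pentylprop-1-ene-1,3,3-tricarboxylic acid (alkene isomer mixture, formed in the flask) | CCCCCC(=CC(=O)O)C(C(=O)O)C(=O)O | intermediate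
5 | 3-pentylpent-2-enedioic acid (E/Z mixture, drawn without geometry) | CCCCCC(=CC(=O)O)CC(=O)O | intermediate
6 | 4-pentyl-2H-pyran-2,6(3H)-dione | CCCCCC1=CC(=O)OC(=O)C1 | intermediate
7 | benzyl alcohol | OCc1ccccc1 | starting material
8 | (2Z)-5-(benzyloxy)-5-oxo-3-pentylpent-2-enoic acid | CCCCC/C(CC(=O)OCc1ccccc1)=C/C(=O)O | intermediate
9 | (2Z)-5-(benzyloxy)-5-oxo-3-pentylpent-2-enoyl chloride | CCCCC/C(CC(=O)OCc1ccccc1)=C/C(Cl)=O | intermediate
10 | tetrahydrofuran | C1CCOC1 | starting material
11 | chlorotri(propan-2-yl)silane | CC(C)[Si](Cl)(C(C)C)C(C)C | starting material
12 | lithium ethenolate (formed in the flask) | [Li+].[O-]C=C | intermediate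
13 | ethenyloxy-tri(propan-2-yl)silane | C=CO[Si](C(C)C)(C(C)C)C(C)C | intermediate
14 | (1,2-dibromoethoxy)tri(propan-2-yl)silane (racemic, formed in the flask) | BrCC(Br)O[Si](C(C)C)(C(C)C)C(C)C | intermediate
15 | [(Z)-2-bromoethenyl]oxy-tri(propan-2-yl)silane | Br/C=C\O[Si](C(C)C)(C(C)C)C(C)C | intermediate
16 | lithium 2-[tri(propan-2-yl)silyloxy]ethynide (formed in the flask) | [Li]C#CO[Si](C(C)C)(C(C)C)C(C)C | intermediate
17 | ethynyloxy-tri(propan-2-yl)silane | C#CO[Si](C(C)C)(C(C)C)C(C)C | intermediate
18 | benzyl (2E)-5-oxo-3-pentylpenta-2,4-dienoate (vinylketene, E expected, formed in the flask) | O=C=C/C(CCCCC)=C/C(=O)OCc1ccccc1 | intermediate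
19 | benzyl (2E)-3-[4-oxo-2-(triisopropylsilyloxy)cyclobut-2-en-1-yl]oct-2-enoate (racemic, formed in the flask) | CCCCC/C(=C\C(=O)OCc1ccccc1)C1C(=O)C=C1O[Si](C(C)C)(C(C)C)C(C)C | intermediate
20 | benzyl (2E,4E)-7-oxo-3-pentyl-5-(triisopropylsilyloxy)hepta-2,4,6-trienoate (dienylketene, formed in the flask) | O=C=C/C(O[Si](C(C)C)(C(C)C)C(C)C)=C\C(CCCCC)=C\C(=O)OCc1ccccc1 | intermediate
21 | benzyl 2-oxo-6-pentyl-4-(triisopropylsilyloxy)cyclohexa-3,5-diene-1-carboxylate (racemic, formed in the flask) | CCCCCC1=CC(O[Si](C(C)C)(C(C)C)C(C)C)=CC(=O)C1C(=O)OCc1ccccc1 | intermediate
22 | benzyl 2-hydroxy-6-pentyl-4-(triisopropylsilyloxy)benzoate | CCCCCc1cc(O[Si](C(C)C)(C(C)C)C(C)C)cc(O)c1C(=O)OCc1ccccc1 | intermediate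
23 | benzyl 2,4-dihydroxy-6-pentylbenzoate | CCCCCc1cc(O)cc(O)c1C(=O)OCc1ccccc1 | intermediate
24 | 1,3-dimethoxy-5-pentylbenzene | CCCCCc1cc(OC)cc(OC)c1 | starting material
25 | 1-bromo-2,4-dimethoxy-6-pentylbenzene | CCCCCc1cc(OC)cc(OC)c1Br | intermediate
26 | (2,4-dimethoxy-6-pentylphenyl)lithium (formed in the flask) | CCCCCc1cc(OC)cc(OC)c1[Li] | intermediate
27 | 2,4-dimethoxy-6-pentylbenzoic acid | CCCCCc1cc(OC)cc(OC)c1C(=O)O | intermediate
28 | 2,4-dimethoxy-6-pentylbenzoyl chloride (formed in the flask) | CCCCCc1cc(OC)cc(OC)c1C(Cl)=O | intermediate
29 | benzyl 4-[(2,4-dimethoxy-6-pentylbenzoyl)oxy]-2-hydroxy-6-pentylbenzoate | CCCCCc1cc(OC(=O)c2c(CCCCC)cc(OC)cc2OC)cc(O)c1C(=O)OCc1ccccc1 | intermediate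
30 | 4-[(2,4-dimethoxy-6-pentylbenzoyl)oxy]-2-hydroxy-6-pentylbenzoic acid | CCCCCc1cc(OC(=O)c2c(CCCCC)cc(OC)cc2OC)cc(O)c1C(=O)O | target

## Step count and risks

Total: 14 steps. Longest linear sequence: 9 steps (steps 1 to 5, 9, 10, 13, 14). The alkyne branch has 3 steps (6 to 8) and the ring A branch 2 steps (11, 12).

**Step 9 (key step, proposed new method).** The most likely failure is that the acyl terminus is captured inside the molecule before the alkyne arrives. This can happen by O-acylation through the ester enolate or by oxa-six-electron closure of the minor ketene geometry, and both lead to a pyranone. Further losses may come from ketene dimerization, from amine-promoted shift of the double bond in cyclobutenone 19 during heating, and from protonation of the siloxyalkyne by the ammonium salt.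

The fallback uses known chemistry and sets out from 24. Ether cleavage with BBr3 in CH2Cl2 gives 5-pentylbenzene-1,3-diol F1. Carboxylation ortho to hydroxyl with MeOMgOCO2Me in DMF at 120 °C gives 2,4-dihydroxy-6-pentylbenzoic acid F2. Alkylation of the carboxylate alone with benzyl bromide and KHCO3 in DMF gives 23, where the route is rejoined. Ring B is then taken from the aromatic pool and not built.

**Step 8.** Elimination from the minor E bromide may be slow. The amide base may attack silicon or induce silyl transfer from oxygen to carbon. The product may hydrolyse on work-up or be lost on evaporation.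

The fallback avoids the siloxyalkyne altogether; it sets out from 9 and comes back at 23. Its alkyne is made separately by known chemistry: KOtBu and trichloroethylene give (E)-1-tert-butoxy-1,2-dichloroethene F3, and n-BuLi followed by methanol gives tert-butoxyethyne F4. Acid chloride 9 is then combined with F4 and NEt3 at 0 to 25 °C. Excess F4 is removed under vacuum because it fragments to ketene when heated, and the residue is heated to give benzyl 4-tert-butoxy-2-hydroxy-6-pentylbenzoate F5. CF3CO2H in CH2Cl2 cleaves the aryl tert-butyl ether to 23.

**Step 5.** The ester carbonyl may close onto the new acid chloride, with loss of benzyl chloride to return anhydride 6, or with loss of HCl to the benzyloxypyranone, before 9 can be used.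

The fallback sets out from 8 and comes back at 22 without an isolated acid chloride. Acid 8 is added slowly to 17, NEt3 and 2-chloro-1-methylpyridinium iodide in toluene. The acyloxypyridinium salt 2-{[(2Z)-5-(benzyloxy)-5-oxo-3-pentylpent-2-enoyl]oxy}-1-methylpyridinium iodide F6 loses 1-methylpyridin-2-one under the action of the base to give ketene 18 in the presence of its trap. The mixture is then heated as in step 9 to reach 22.

**Step 13.** Acylation may be sluggish because of the two ortho substituents of 28, and forcing it may bring in the C2 hydroxyl or give the bis-ester.

The fallback sets out from 27 and 22 and comes back at 29, leaving out phenol 23. Acid 27 is converted with cyanuric fluoride and pyridine into 2,4-dimethoxy-6-pentylbenzoyl fluoride F7. F7 is combined with silyl ether 22 and a catalytic amount of Bu4NF. Fluoride unmasks only the C4 phenoxide, which takes up the acyl fluoride and releases fluoride again, so the C2 hydroxyl is never offered as a nucleophile.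

## Further compounds

F1 | step 9 | 5-pentylbenzene-1,3-diol | CCCCCc1cc(O)cc(O)c1
F2 | step 9 | 2,4-dihydroxy-6-pentylbenzoic acid | CCCCCc1cc(O)cc(O)c1C(=O)O
F3 | step 8 | (E)-1-tert-butoxy-1,2-dichloroethene | Cl/C=C(/Cl)OC(C)(C)C
F4 | step 8 | tert-butoxyethyne | C#COC(C)(C)C
F5 | step 8 | benzyl 4-tert-butoxy-2-hydroxy-6-pentylbenzoate | CCCCCc1cc(OC(C)(C)C)cc(O)c1C(=O)OCc1ccccc1
F6 | step 5 | 2-{[(2Z)-5-(benzyloxy)-5-oxo-3-pentylpent-2-enoyl]oxy}-1-methylpyridinium iodide | CCCCC/C(CC(=O)OCc1ccccc1)=C/C(=O)Oc1cccc[n+]1C.[I-]
F7 | step 13 | 2,4-dimethoxy-6-pentylbenzoyl fluoride | CCCCCc1cc(OC)cc(OC)c1C(F)=O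
A1 | alternative 1 | 1-bromo-2-iodo-3,5-dimethoxybenzene | COc1cc(Br)c(I)c(OC)c1
A2 | alternative 1 | 3,5-dimethoxybenzyne (1,2-didehydro-3,5-dimethoxybenzene) | COC1=CC(OC)=CC#C1
A3 | alternative 1 | 2,4-dimethoxy-6-pentylbenzoic acid | CCCCCc1cc(OC)cc(OC)c1C(=O)O
A4 | alternative 2 | (E)-non-3-en-2-one | CCCCC/C=C/C(C)=O
A5 | alternative 2 | methyl 2-hydroxy-4-oxo-6-pentylcyclohex-1-ene-1-carboxylate (racemic) | CCCCCC1CC(=O)CC(O)=C1C(=O)OC
A6 | alternative 2 | methyl 2,4-dimethoxy-6-pentylbenzoate | CCCCCc1cc(OC)cc(OC)c1C(=O)OC
A7 | alternative 3 | 6-(2,4-dioxononyl)-2,2-dimethyl-4H-1,3-dioxin-4-one | CCCCCC(=O)CC(=O)CC1=CC(=O)OC(C)(C)O1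
A8 | alternative 3 | benzyl 3,5,7-trioxododecanoate | CCCCCC(=O)CC(=O)CC(=O)CC(=O)OCc1ccccc1
A9 | alternative 3 | benzyl 2,4-dihydroxy-6-pentylbenzoate | CCCCCc1cc(O)cc(O)c1C(=O)OCc1ccccc1
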